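Numbering: ring A = carbocycle C1–C10 (E-alkene C1=C10, OAc at C2 and C6). Ring C = cis-epoxide C4–C5. Ring B = lactone C7–C8–O–C12(=O)–C11(=C13H2).
Cuts: (a) remove the ring-B oxygen between C12 and C8 (retro-Baeyer–Villiger) to reach the 2-methylenecyclobutanone C7–C8–C12–C11. (b) Cut C11–C12 and C7–C8 together (retro [2+2]) to reach an open chain with a ketene C8=C12=O and a terminal allene C7=C11=C13. (c) Cut C6–C7 (acetylide plus lactone) and C2–C3 (methallylation of an enal).
Enabling feature: ring B, with C11=C13 exocyclic next to its carbonyl C12, is the one-oxygen homologue of the four-membered ring formed from a ketene and the internal π bond of a monosubstituted allene. C11 is the central allene carbon, so the regiochemistry and the methylene group need no extra steps.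
Forward order: linear chain, then a temporary dihydropyranone ring (O–C2–C3–C4–C5–C6) that fixes the Z geometry of C4=C5 and carries ring C. The ring is opened by an acetylide, the allene and diazoketone are installed, one step closes ring A and the four-membered ring, and oxygen insertion gives ring B.
Stereochemistry: C2 comes from a Keck methallylation. C4/C5 follow from C2 by anti epoxidation on the temporary ring. C6 comes from a chelation-controlled reduction. C7 follows from C6 (Felkin–Anh type). C8 is set cis to C7 by the ketene cycloaddition and is retained in the oxygen insertion.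
Key step: step 16

Remark: CIP descriptors are quoted with target locants. They change where substituent priorities change (C5 in 12 and 15, C7 in 27) although the spatial arrangement stays the same. Compound 15 is drawn in its open form, although it may rest partly as the six-membered hemiketal.

Step 1
Reactants: 1 but-3-yn-1-ol
Product: 2 tert-butyl(but-3-yn-1-yloxy)diphenylsilane
Conditions: TBDPSCl, imidazole, CH2Cl2, 0 °C to rt
Reagents that add atoms: tert-butyl(chloro)diphenylsilane, CC(C)(C)[Si](Cl)(c1ccccc1)c1ccccc1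
Why: Routine silylation of a primary alcohol; the TBDPS ether should outlast the alkyllithium, the alkaline peroxide and the later selective removal of a TBS ether.

Step 2
Reactants: 2 tert-butyl(but-3-yn-1-yloxy)diphenylsilane
Product: 4 (E)-tert-butyl[(4-iodo-3-methylbut-3-en-1-yl)oxy]diphenylsilane, via alkenyldimethylalane 3 (not isolated)
Conditions: Me3Al, Cp2ZrCl2 (cat.), CH2Cl2, 0 °C to rt; then I2, THF, −30 °C
Reagents that add atoms: trimethylaluminium, C[Al](C)C; iodine, II
Why: Negishi zirconium-catalysed carboalumination adds methyl and aluminium syn across the terminal alkyne (methyl to the internal carbon), and iodinolysis proceeds with retention, which fixes the E geometry of C1=C10.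

Step 3
Reactants: 4 (E)-tert-butyl[(4-iodo-3-methylbut-3-en-1-yl)oxy]diphenylsilane
Product: 6 (E)-5-(tert-butyldiphenylsilyloxy)-3-methylpent-2-enal, via alkenyllithium 5 (not isolated)
Conditions: t-BuLi (2 equiv), Et2O, −78 °C; then DMF, −78 °C to 0 °C
Reagents that add atoms: N,N-dimethylformamide, CN(C)C=O; tert-butyllithium, [Li]C(C)(C)C (supplies only the lithium of 5)
Why: Iodine–lithium exchange with retention of alkene geometry followed by formylation with DMF is a standard route to E-enals.

Step 4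
Reactants: 6 (E)-5-(tert-butyldiphenylsilyloxy)-3-methylpent-2-enal; 7 tributyl(2-methylallyl)stannane
Product: 8 (4S,5E)-8-(tert-butyldiphenylsilyloxy)-2,6-dimethylocta-1,5-dien-4-ol
Conditions: (S)-BINOL, Ti(OiPr)4 (cat.), 4 Å MS, CH2Cl2, −20 °C
Reagents that add atoms: none
Why: Keck asymmetric methallylation; by analogy with the established sense of the (S)-BINOL–titanium Lewis acid, the stannane should add to the Si face of the enal and set C2 as S.

Step 5
Reactants: 8 (4S,5E)-8-(tert-butyldiphenylsilyloxy)-2,6-dimethylocta-1,5-dien-4-ol; 9 acryloyl chloride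
Product: 10 (4S,5E)-8-(tert-butyldiphenylsilyloxy)-2,6-dimethylocta-1,5-dien-4-yl prop-2-enoate
Conditions: iPr2NEt, DMAP (cat.), CH2Cl2, 0 °C
Reagents that add atoms: none
Why: Plain O-acylation of a secondary alcohol that does not touch the C2 stereocentre and brings in C5 and C6.

Step 6
Reactants: 10 (4S,5E)-8-(tert-butyldiphenylsilyloxy)-2,6-dimethylocta-1,5-dien-4-yl prop-2-enoate
Product: 11 (6S)-6-[(1E)-4-(tert-butyldiphenylsilyloxy)-2-methylbut-1-en-1-yl]-4-methyl-5,6-dihydro-2H-pyran-2-one
Conditions: second-generation Grubbs catalyst RuCl2(=CHPh)(PCy3)(H2IMes) (cat.), CH2Cl2 (2 mM), reflux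
Reagents that add atoms: none
Why: Ring-closing metathesis of an acrylate with a 1,1-disubstituted alkene is a known route to 4-methyl-dihydropyranones, and the six-membered ring can hold C4=C5 only in the Z geometry that the cis-epoxide needs.

Step 7
Reactants: 11 (6S)-6-[(1E)-4-(tert-butyldiphenylsilyloxy)-2-methylbut-1-en-1-yl]-4-methyl-5,6-dihydro-2H-pyran-2-one
Product: 12 (1R,4S,6R)-4-[(1E)-4-(tert-butyldiphenylsilyloxy)-2-methylbut-1-en-1-yl]-6-methyl-3,7-dioxabicyclo[4.1.0]heptan-2-one
Conditions: 30% aq H2O2, NaOH, MeOH, 0 °C; work-up at pH 4–5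
Reagents that add atoms: hydrogen peroxide, OO
Why: Weitz–Scheffer nucleophilic epoxidation touches only the electron-poor C4=C5 bond, and hydroperoxide should add axially to C4 anti to the pseudo-equatorial side chain at C2, as is usual for 6-substituted dihydropyranones, which sets C4 (R) and C5 from C2.

Step 8
Reactants: 12 epoxy lactone (1R,4S,6R); 13 tert-butyldimethyl(prop-2-yn-1-yloxy)silane
Product: 15 1-{(2R,3R)-3-[(2S,3E)-6-(tert-butyldiphenylsilyloxy)-2-hydroxy-4-methylhex-3-en-1-yl]-3-methyloxiran-2-yl}-4-(tert-butyldimethylsilyloxy)but-2-yn-1-one, via lithium acetylide 14 (not isolated)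
Conditions: 13, n-BuLi, THF, −78 °C; then 12, −78 °C; quench cold
Reagents that add atoms: n-butyllithium, [Li]CCCC (supplies only the lithium of 14)
Why: Acylation of a lithium acetylide by a δ-lactone stops at the ketone level because the lithium hemiketal persists at −78 °C; the step forms C6–C7, opens the temporary ring and frees the C2 hydroxyl.

Step 9
Reactants: 15 hydroxy epoxy ynone (2S,4R,5R)
Product: 16 (1S)-1-{(2S,3R)-3-[(2S,3E)-6-(tert-butyldiphenylsilyloxy)-2-hydroxy-4-methylhex-3-en-1-yl]-3-methyloxiran-2-yl}-4-(tert-butyldimethylsilyloxy)but-2-yn-1-ol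
Conditions: Zn(BH4)2, Et2O, −30 °C to 0 °C
Reagents that add atoms: none
Why: Chelation-controlled reduction of an α,β-epoxy ketone; zinc ties the carbonyl and epoxide oxygens together and hydride should enter from the side of H5, away from C4, giving the erythro epoxy alcohol (C6 = S).

Step 10
Reactants: 16 epoxy diol (2S,4R,5S,6S)
Product: 17 (1S)-1-{(2S,3R)-3-[(2S,3E)-2-acetoxy-6-(tert-butyldiphenylsilyloxy)-4-methylhex-3-en-1-yl]-3-methyloxiran-2-yl}-4-(tert-butyldimethylsilyloxy)but-2-yn-1-yl acetate
Conditions: Ac2O, pyridine, DMAP (cat.), CH2Cl2, 0 °C to rt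
Reagents that add atoms: acetic anhydride, CC(=O)OC(C)=O
Why: One acetylation installs both acetates of the target on the C2 and C6 hydroxyls without touching any stereocentre.

Step 11
Reactants: 17 diacetate bis-silyl ether
Product: 18 (1S)-1-{(2S,3R)-3-[(2S,3E)-2-acetoxy-6-(tert-butyldiphenylsilyloxy)-4-methylhex-3-en-1-yl]-3-methyloxiran-2-yl}-4-hydroxybut-2-yn-1-yl acetate
Conditions: HF·pyridine, pyridine, THF, 0 °C
Reagents that add atoms: none
Why: A primary TBS ether is cleaved by buffered HF·pyridine well before a TBDPS ether, and acetates and trisubstituted epoxides are known to tolerate this reagent.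

Step 12
Reactants: 18 propargylic alcohol (2S,4R,5S,6S)
Product: 21 (1S)-1-{(2S,3R)-3-[(2S,3E)-2-acetoxy-6-(tert-butyldiphenylsilyloxy)-4-methylhex-3-en-1-yl]-3-methyloxiran-2-yl}buta-2,3-dien-1-yl acetate, via propargyl sulfonylhydrazine 19 (not isolated), via propargyl diazene 20 (not isolated)
Conditions: PPh3, DEAD, 2-nitrobenzenesulfonohydrazide, THF, −15 °C; then rt
Reagents that add atoms: 2-nitrobenzenesulfonohydrazide, NNS(=O)(=O)c1ccccc1[N+](=O)[O-] (its N and S atoms stand only in 19 and 20)
Why: Myers allene synthesis; Mitsunobu displacement at the primary propargylic carbon C13, loss of sulfinic acid and a retro-ene loss of N2 deliver hydrogen to C7 and give the terminal allene C7=C11=C13 under neutral conditions.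

Step 13
Reactants: 21 allenyl diacetate silyl ether
Product: 22 (1S)-1-{(2S,3R)-3-[(2S,3E)-2-acetoxy-6-hydroxy-4-methylhex-3-en-1-yl]-3-methyloxiran-2-yl}buta-2,3-dien-1-yl acetate
Conditions: TBAF, AcOH (1:1), THF, 0 °C to rt
Reagents that add atoms: none
Why: Acetic-acid-buffered fluoride removes the TBDPS group without acetate cleavage or migration.

Step 14
Reactants: 22 primary alcohol
Product: 23 (3E,5S)-5-acetoxy-6-{(2R,3S)-3-[(1S)-1-acetoxybuta-2,3-dien-1-yl]-2-methyloxiran-2-yl}-3-methylhex-3-enoic acid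
Conditions: TEMPO (cat.), PhI(OAc)2, MeCN/H2O, rt
Reagents that add atoms: water, O
Why: Oxoammonium oxidation takes a primary alcohol through the aldehyde hydrate to the acid near neutral pH, so the β,γ-alkene should not move into conjugation and the allene, epoxide and acetates stay intact.

Step 15
Reactants: 23 β,γ-unsaturated acid
Product: 25 (4E,6S)-6-acetoxy-7-{(2R,3S)-3-[(1S)-1-acetoxybuta-2,3-dien-1-yl]-2-methyloxiran-2-yl}-1-diazo-4-methylhept-4-en-2-one, via mixed anhydride 24 (not isolated)
Conditions: i-BuOCOCl, N-methylmorpholine, THF, −20 °C; then CH2N2, Et2O, 0 °C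
Reagents that add atoms: diazomethane, C=[N+]=[N-]; isobutyl chloroformate, CC(C)COC(=O)Cl (its atoms stand only in 24)
Why: This is the first half of an Arndt–Eistert sequence; the weak base and low temperature should avoid deprotonation at C9 and the vinylogous loss of the C2 acetate.

Step 16
Reactants: 25 diazoketone (2S,4R,5S,6S)
Product: 27 cis-fused 2-methylenecyclobutanone (2S,4R,5S,6S,7S,8R) that is the target skeleton lacking the ring-B oxygen so that C12 is bonded directly to C8, via aldoketene 26 (not isolated)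
Conditions: hν (365 nm LED), dry degassed toluene (0.3 mM), −40 °C; then dark, 110 °C
Reagents that add atoms: none
Why: Proposed new method: irradiation expels N2 and triggers the Wolff rearrangement (C9 shifts from the acyl carbon, the future C12, to the diazo carbon, the future C8), so the aldoketene 26 is made cold and free of base, salt or nucleophile, and on warming in the dark it should add across the internal allene π bond in a concerted but asynchronous [π2s+π2a] cycloaddition in which the electrophilic C12 bonds to the central allene carbon C11 slightly ahead of the C8–C7 bond. The closest known reaction type is the intramolecular ketene–allene [2+2] cycloaddition that gives 7-methylenebicyclo[3.2.0]heptan-6-ones through three- and four-atom tethers; what is new is the eight-atom tether, that is, closure of a ten-membered ring. The four-membered ring (C7, C8, C12, C11) closes by the cycloaddition itself and ring A closes in the fused mode through the same C7–C8 bond, the chain being folded beforehand by its two rigid turns, the cis-epoxide C4–C5 and the E-alkene C1=C10. C8 should end up cis to C7 (H7 and H8 on one face) because the ketene approaches with its hydrogen toward the allene and the twist of the cycloaddition turns its larger substituent C9 to the side of C6, while C7 is controlled by C6, since the enolate-like C8 should close on the cation-like C7 anti to the C6–OAc bond with H6 next to C11 (Felkin–Anh-type arrangement, gauche C5–C6–C7–C8), which corresponds to 7S in 27 and 7R in the target. The step needs the internal π bond C7=C11 and not the terminal C11=C13 to react (favoured by the better stabilised secondary positive charge at C7), needs C1=C10 to stay out (it sits one atom from C8 and could only give a bicyclopentanone), and needs ring closure to outrun ketene dimerisation (high dilution, no amine or ammonium salt to catalyse it).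

Step 17
Reactants: 27 cis-fused 2-methylenecyclobutanone
Product: 28 (1(10)E,2S,4R,5S,6S,7R,8R)-2,6-diacetoxy-4,5-epoxygermacra-1(10),11(13)-dien-12,8-olide
Conditions: 30% aq H2O2, AcOH, NaOAc, 0–5 °C
Reagents that add atoms: hydrogen peroxide, OO
Why: Baeyer–Villiger oxidation; strain release lets the cyclobutanone carbonyl take up H2O2 under conditions that leave isolated alkenes alone, and the secondary sp3 carbon C8 should migrate in preference to the sp2 carbon C11 and with retention, so oxygen enters between C12 and C8 and ring B results.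

Compound list
1 | but-3-yn-1-ol | C#CCCO | starting material
2 | tert-butyl(but-3-yn-1-yloxy)diphenylsilane | C#CCCO[Si](c1ccccc1)(c1ccccc1)C(C)(C)C | intermediate
3 | (E)-[4-(tert-butyldiphenylsilyloxy)-2-methylbut-1-en-1-yl]dimethylalane | C[Al](C)/C=C(\C)CCO[Si](c1ccccc1)(c1ccccc1)C(C)(C)C | intermediate
4 | (E)-tert-butyl[(4-iodo-3-methylbut-3-en-1-yl)oxy]diphenylsilane | I/C=C(\C)CCO[Si](c1ccccc1)(c1ccccc1)C(C)(C)C | intermediate
5 | (E)-[4-(tert-butyldiphenylsilyloxy)-2-methylbut-1-en-1-yl]lithium | [Li]/C=C(\C)CCO[Si](c1ccccc1)(c1ccccc1)C(C)(C)C | intermediate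
6 | (E)-5-(tert-butyldiphenylsilyloxy)-3-methylpent-2-enal | O=C/C=C(\C)CCO[Si](c1ccccc1)(c1ccccc1)C(C)(C)C | intermediate
7 | tributyl(2-methylallyl)stannane | C=C(C)C[Sn](CCCC)(CCCC)CCCC | starting material
8 | (4S,5E)-8-(tert-butyldiphenylsilyloxy)-2,6-dimethylocta-1,5-dien-4-ol | CC(C)(C)[Si](OCC/C(C)=C/[C@@H](O)CC(C)=C)(c1ccccc1)c1ccccc1 | intermediate
9 | acryloyl chloride | C=CC(=O)Cl | starting material
10 | (4S,5E)-8-(tert-butyldiphenylsilyloxy)-2,6-dimethylocta-1,5-dien-4-yl prop-2-enoate | CC(C)(C)[Si](OCC/C(C)=C/[C@@H](OC(=O)C=C)CC(C)=C)(c1ccccc1)c1ccccc1 | intermediate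
11 | (6S)-6-[(1E)-4-(tert-butyldiphenylsilyloxy)-2-methylbut-1-en-1-yl]-4-methyl-5,6-dihydro-2H-pyran-2-one | CC(C)(C)[Si](OCC/C(C)=C/[C@@H]1CC(C)=CC(=O)O1)(c1ccccc1)c1ccccc1 | intermediate
12 | (1R,4S,6R)-4-[(1E)-4-(tert-butyldiphenylsilyloxy)-2-methylbut-1-en-1-yl]-6-methyl-3,7-dioxabicyclo[4.1.0]heptan-2-one | CC(C)(C)[Si](OCC/C(C)=C/[C@@H]1C[C@@]2(C)O[C@H]2C(=O)O1)(c1ccccc1)c1ccccc1 | intermediate
13 | tert-butyldimethyl(prop-2-yn-1-yloxy)silane | C#CCO[Si](C)(C)C(C)(C)C | starting material
14 | lithium 3-(tert-butyldimethylsilyloxy)prop-1-yn-1-ide | [Li]C#CCO[Si](C)(C)C(C)(C)C | intermediate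
15 | 1-{(2R,3R)-3-[(2S,3E)-6-(tert-butyldiphenylsilyloxy)-2-hydroxy-4-methylhex-3-en-1-yl]-3-methyloxiran-2-yl}-4-(tert-butyldimethylsilyloxy)but-2-yn-1-one (open form) | CC(C)(C)[Si](OCC/C(C)=C/[C@@H](O)C[C@@]1(C)O[C@H]1C(=O)C#CCO[Si](C)(C)C(C)(C)C)(c1ccccc1)c1ccccc1 | intermediate
16 | (1S)-1-{(2S,3R)-3-[(2S,3E)-6-(tert-butyldiphenylsilyloxy)-2-hydroxy-4-methylhex-3-en-1-yl]-3-methyloxiran-2-yl}-4-(tert-butyldimethylsilyloxy)but-2-yn-1-ol | CC(C)(C)[Si](OCC/C(C)=C/[C@@H](O)C[C@@]1(C)O[C@H]1[C@@H](O)C#CCO[Si](C)(C)C(C)(C)C)(c1ccccc1)c1ccccc1 | intermediate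
17 | diacetate of 16 (2S,4R,5S,6S) | CC(C)(C)[Si](OCC/C(C)=C/[C@@H](OC(C)=O)C[C@@]1(C)O[C@H]1[C@@H](OC(C)=O)C#CCO[Si](C)(C)C(C)(C)C)(c1ccccc1)c1ccccc1 | intermediate
18 | (1S)-1-{(2S,3R)-3-[(2S,3E)-2-acetoxy-6-(tert-butyldiphenylsilyloxy)-4-methylhex-3-en-1-yl]-3-methyloxiran-2-yl}-4-hydroxybut-2-yn-1-yl acetate | CC(C)(C)[Si](OCC/C(C)=C/[C@@H](OC(C)=O)C[C@@]1(C)O[C@H]1[C@@H](OC(C)=O)C#CCO)(c1ccccc1)c1ccccc1 | intermediate
19 | N-propargyl-N-(2-nitrobenzenesulfonyl)hydrazine derived from 18 (nitrogen at C13) | CC(C)(C)[Si](OCC/C(C)=C/[C@@H](OC(C)=O)C[C@@]1(C)O[C@H]1[C@@H](OC(C)=O)C#CCN(N)S(=O)(=O)c2ccccc2[N+](=O)[O-])(c1ccccc1)c1ccccc1 | intermediate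
20 | propargyl diazene derived from 19 (HN=N at C13) | CC(C)(C)[Si](OCC/C(C)=C/[C@@H](OC(C)=O)C[C@@]1(C)O[C@H]1[C@@H](OC(C)=O)C#CCN=N)(c1ccccc1)c1ccccc1 | intermediate
21 | (1S)-1-{(2S,3R)-3-[(2S,3E)-2-acetoxy-6-(tert-butyldiphenylsilyloxy)-4-methylhex-3-en-1-yl]-3-methyloxiran-2-yl}buta-2,3-dien-1-yl acetate | CC(C)(C)[Si](OCC/C(C)=C/[C@@H](OC(C)=O)C[C@@]1(C)O[C@H]1[C@@H](OC(C)=O)C=C=C)(c1ccccc1)c1ccccc1 | intermediate
22 | (1S)-1-{(2S,3R)-3-[(2S,3E)-2-acetoxy-6-hydroxy-4-methylhex-3-en-1-yl]-3-methyloxiran-2-yl}buta-2,3-dien-1-yl acetate | OCC/C(C)=C/[C@@H](OC(C)=O)C[C@@]1(C)O[C@H]1[C@@H](OC(C)=O)C=C=C | intermediate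
23 | (3E,5S)-5-acetoxy-6-{(2R,3S)-3-[(1S)-1-acetoxybuta-2,3-dien-1-yl]-2-methyloxiran-2-yl}-3-methylhex-3-enoic acid | OC(=O)C/C(C)=C/[C@@H](OC(C)=O)C[C@@]1(C)O[C@H]1[C@@H](OC(C)=O)C=C=C | intermediate
24 | isobutyl carbonic mixed anhydride of 23 | CC(C)COC(=O)OC(=O)C/C(C)=C/[C@@H](OC(C)=O)C[C@@]1(C)O[C@H]1[C@@H](OC(C)=O)C=C=C | intermediate
25 | (4E,6S)-6-acetoxy-7-{(2R,3S)-3-[(1S)-1-acetoxybuta-2,3-dien-1-yl]-2-methyloxiran-2-yl}-1-diazo-4-methylhept-4-en-2-one | [N-]=[N+]=CC(=O)C/C(C)=C/[C@@H](OC(C)=O)C[C@@]1(C)O[C@H]1[C@@H](OC(C)=O)C=C=C | intermediate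
26 | aldoketene O=C12=C8H–C9H2–C10(CH3)=C1H– carrying the rest of the chain of 25 (2S,4R,5S,6S) | O=C=CC/C(C)=C/[C@@H](OC(C)=O)C[C@@]1(C)O[C@H]1[C@@H](OC(C)=O)C=C=C | intermediate
27 | cis-fused 2-methylenecyclobutanone (2S,4R,5S,6S,7S,8R), target skeleton lacking the ring-B oxygen | C=C1C(=O)[C@@H]2C/C(C)=C/[C@@H](OC(C)=O)C[C@@]3(C)O[C@H]3[C@@H](OC(C)=O)[C@H]12 | intermediate
28 | (1(10)E,2S,4R,5S,6S,7R,8R)-2,6-diacetoxy-4,5-epoxygermacra-1(10),11(13)-dien-12,8-olide | C=C1C(=O)O[C@@H]2C/C(C)=C/[C@@H](OC(C)=O)C[C@@]3(C)O[C@H]3[C@@H](OC(C)=O)[C@H]12 | target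

Total step count: 17. Longest linear sequence: 17 steps (from 1).

Steps most likely to fail

1. Step 16.
- What may go wrong: closure of the ten-membered ring may be too slow for an unactivated aldoketene, so oligomerisation or capture by adventitious water may win. The terminal allene π bond may react instead of the internal one. The facial selectivity at C7 may be poor.
- Fallback (known chemistry, sets out from 18, comes back at 28): the two bonds are made separately. The chain-end carbon of 18 becomes C8, and C12 comes from CO.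
- Hydroxyl-directed trans-hydrostannation of the alkyne (Bu3SnH, [(C5Me5)RuCl]4, CH2Cl2) should place tin at C11 and give the (Z)-alkenylstannane F1.
- Oxidative methoxycarbonylation (Pd(OAc)2, Ph3As, 1,4-benzoquinone, CO, MeOH) should give the 2-(hydroxymethyl)enoate F2.
- TBAF/AcOH should give the diol F3.
- Corey–Kim bromination (NBS, Me2S), which is selective for the allylic alcohol, should give the allylic bromide F4.
- Dess–Martin periodinane should give the bromo aldehyde F5.
- A Nozaki–Hiyama-type macrocyclic allylation with CrCl2 (THF, high dilution), of the kind used for ten-membered germacranolide rings, would close C7–C8. The resulting alkoxide would lactonise onto the methyl ester to give 28.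

2. Step 17.
- What may go wrong: the peroxide may attack the exocyclic enone or the C1=C10 alkene. The vinylic carbon may migrate in place of C8. The sensitive enone may polymerise.
- Fallback (sets out from 27, comes back at 28): the enone is masked before the oxygen insertion.
- Conjugate addition of Me2NH (THF, 0 °C) should give the Mannich base F6.
- In H2O2/AcOH the protonated amine should be shielded from oxidation and should lower the migratory aptitude of C11, so the Baeyer–Villiger step should give the amino lactone F7.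
- MeI should give the methiodide F8, and aqueous NaHCO3 should eliminate trimethylamine to restore C11=C13 in 28.

3. Step 7.
- What may go wrong: conjugate addition of hydroperoxide to the β-methyl-substituted lactone may be slow. The lactone may hydrolyse, or open by vinylogous elimination. The facial selectivity may be poor.
- Fallback (sets out from 11, comes back at 12): the epoxide is set by reagent control on the open chain.
- DIBAL-H (CH2Cl2, −78 °C to 0 °C) should give the (Z)-diol F9.
- Sharpless asymmetric epoxidation with L-(+)-diethyl tartrate, Ti(OiPr)4 and one equivalent of t-BuOOH should follow. The primary allylic alcohol should react ahead of the hindered secondary one, and the facial sense follows that known for nerol, giving the epoxy diol F10.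
- TEMPO/PhI(OAc)2 oxidative lactonisation of the 1,5-diol would return 12.

Further compounds
F1 | step 16 | (Z)-alkenylstannane from 18 (Bu3Sn at C11, CH2OH at C11 trans to C6) | CC(C)(C)[Si](OCC/C(C)=C/[C@@H](OC(C)=O)C[C@@]1(C)O[C@H]1[C@@H](OC(C)=O)/C=C(/CO)[Sn](CCCC)(CCCC)CCCC)(c1ccccc1)c1ccccc1
F2 | step 16 | methyl (Z)-2-(hydroxymethyl)enoate (CO2Me at C11 cis to C6) | CC(C)(C)[Si](OCC/C(C)=C/[C@@H](OC(C)=O)C[C@@]1(C)O[C@H]1[C@@H](OC(C)=O)/C=C(/CO)C(=O)OC)(c1ccccc1)c1ccccc1
F3 | step 16 | diol from F2 (TBDPS removed) | OCC/C(C)=C/[C@@H](OC(C)=O)C[C@@]1(C)O[C@H]1[C@@H](OC(C)=O)/C=C(/CO)C(=O)OC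
F4 | step 16 | methyl 2-(bromomethyl)enoate with free primary alcohol | OCC/C(C)=C/[C@@H](OC(C)=O)C[C@@]1(C)O[C@H]1[C@@H](OC(C)=O)/C=C(/CBr)C(=O)OC
F5 | step 16 | bromo aldehyde (C8 aldehyde, C13 bromide) | O=CC/C(C)=C/[C@@H](OC(C)=O)C[C@@]1(C)O[C@H]1[C@@H](OC(C)=O)/C=C(/CBr)C(=O)OC
F6 | step 17 | dimethylamine adduct of 27 (C11 epimers) | CN(C)CC1C(=O)[C@@H]2C/C(C)=C/[C@@H](OC(C)=O)C[C@@]3(C)O[C@H]3[C@@H](OC(C)=O)[C@H]12
F7 | step 17 | α-(dimethylaminomethyl) lactone (C11 epimers) | CN(C)CC1C(=O)O[C@@H]2C/C(C)=C/[C@@H](OC(C)=O)C[C@@]3(C)O[C@H]3[C@@H](OC(C)=O)[C@H]12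
F8 | step 17 | methiodide of F7 | C[N+](C)(C)CC1C(=O)O[C@@H]2C/C(C)=C/[C@@H](OC(C)=O)C[C@@]3(C)O[C@H]3[C@@H](OC(C)=O)[C@H]12.[I-]
F9 | step 7 | (2Z,5S,6E)-9-(tert-butyldiphenylsilyloxy)-3,7-dimethylnona-2,6-diene-1,5-diol | CC(C)(C)[Si](OCC/C(C)=C/[C@@H](O)C/C(C)=C\CO)(c1ccccc1)c1ccccc1
F10 | step 7 | 2,3-epoxide of F9 (target locants 2S,4R,5S) | CC(C)(C)[Si](OCC/C(C)=C/[C@@H](O)C[C@@]1(C)O[C@H]1CO)(c1ccccc1)c1ccccc1
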